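**Retrosynthetic overview**

1. The strategy rests on the cis-fused 2-methoxycyclohex-2-ene-1,4-dione ring. Its quaternary carbon Cq (bearing the chromon-2-yl group) is bonded to C12 and its ring-fusion CH (Cf) to C15, so it shares the Cq–Cf bond with the cyclohexene ring C12–C13=C14–C15–Cf–Cq. This is a quinone/diene Diels–Alder retron in which C11, the chromonyl group and H on Cf are mutually cis, that is, the quinone-endo adduct of a 12Z diene.
2. Disconnections: C7=O back to a 7α-allylic alcohol; C12–Cq and C15–Cf by an intramolecular [4+2]; the quinone back to the 2',4',5'-trimethoxyaryl ring of a flavone. The two halves are held by a traceless O7–SiMe2–C3(chromone) tether, possible because chromone C3 ends as C–H and C7 as an oxygenated carbon.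
3. Diene half from (+)-sclareolide (C5 and C10 bought; 9α-OH by α-epoxidation and epoxide-to-allylic-alcohol isomerisation; 7α-OH by SeO2; 12Z diene by iodo-Wittig olefination and Stille coupling). Flavone half by the Baker–Venkataraman route.
4. Ring order: decalin bought; chromone pyranone ring by cyclodehydration; cyclohexene ring and a temporary ten-membered siloxane ring together in the cycloaddition that turns flavone ring B into the ene-dione ring; siloxane ring then opened, silicon removed, C7 oxidised last.

Key step: step 19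

Remark: labdane numbering is used for the terpenoid half (α = face opposite the C10 methyl); Cq and Cf are the quaternary and the CH ring-fusion carbons of the ene-dione ring; the decalin of the target is assumed to have the absolute configuration of (+)-sclareolide, as its SMILES indicates.

**Route**

Step 1
Reactants: 1 (+)-sclareolide
Product: 2 methyl 13,14,15,16-tetranorlabd-8-en-12-oate
Conditions: conc. H2SO4, MeOH, reflux
Reagents that add atoms: methanol, CO
Why: Acid-catalysed methanolysis of the lactone with E1 dehydration at C8, run to equilibrium so that the tetrasubstituted 8(9)-alkene should predominate; the C9 centre is erased on purpose and rebuilt in step 4, while C5 and C10 are untouched.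

Step 2
Reactants: 2 methyl 13,14,15,16-tetranorlabd-8-en-12-oate
Product: 3 13,14,15,16-tetranorlabd-8-en-12-ol
Conditions: LiAlH4, THF, 0 °C
Reagents that add atoms: none
Why: Hydride reduction of the ester to the primary alcohol; the tetrasubstituted alkene is inert to LiAlH4.

Step 3
Reactants: 3 13,14,15,16-tetranorlabd-8-en-12-ol
Product: 4 12-(tert-butyldimethylsilyloxy)-13,14,15,16-tetranorlabd-8-ene
Conditions: TBSCl, imidazole, DMF, rt
Reagents that add atoms: tert-butyldimethylsilyl chloride, CC(C)(C)[Si](C)(C)Cl
Why: Silyl ether formation at the primary alcohol, to carry C12 through the epoxidation and the allylic oxidation.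

Step 4
Reactants: 4 12-(tert-butyldimethylsilyloxy)-13,14,15,16-tetranorlabd-8-ene
Product: 5 8α,9α-epoxy-12-(tert-butyldimethylsilyloxy)-13,14,15,16-tetranorlabdane
Conditions: mCPBA, CH2Cl2, 0 °C
Reagents that add atoms: 3-chloroperbenzoic acid, OOC(=O)c1cccc(Cl)c1
Why: Prilezhaev epoxidation of the electron-rich tetrasubstituted alkene from the α face, anti to the axial C10 methyl, which should set the C9–O bond α.

Step 5
Reactants: 5 8α,9α-epoxy-12-(tert-butyldimethylsilyloxy)-13,14,15,16-tetranorlabdane
Product: 6 12-(tert-butyldimethylsilyloxy)-13,14,15,16-tetranorlabd-8(17)-en-9α-ol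
Conditions: Et2AlCl, lithium 2,2,6,6-tetramethylpiperidide (from the amine and n-BuLi), toluene, 0 °C
Reagents that add atoms: none
Why: Base-promoted epoxide-to-allylic-alcohol isomerisation, in which the bulky aluminium amide binds the epoxide oxygen and removes a proton from the least hindered β-carbon (the C17 methyl) in a cyclic syn-elimination, so that C8–O breaks and the 9α-oxygen keeps its configuration.

Step 6
Reactants: 6 12-(tert-butyldimethylsilyloxy)-13,14,15,16-tetranorlabd-8(17)-en-9α-ol
Product: 7 12-(tert-butyldimethylsilyloxy)-13,14,15,16-tetranorlabd-8(17)-ene-7α,9α-diol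
Conditions: SeO2 (cat.), t-BuOOH, CH2Cl2, 0 °C to rt
Reagents that add atoms: tert-butyl hydroperoxide, CC(C)(C)OO; selenium dioxide (catalytic oxygen carrier), O=[Se]=O
Why: SeO2 allylic oxidation (ene reaction, then [2,3]-sigmatropic shift) at C7, the only allylic carbon that bears hydrogen, with axial delivery of oxygen on the α face as is usual for exocyclic 8(17)-alkenes of this ring system, giving the 7α-alcohol with the exocyclic alkene restored.

Step 7
Reactants: 7 12-(tert-butyldimethylsilyloxy)-13,14,15,16-tetranorlabd-8(17)-ene-7α,9α-diol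
Product: 8 7α,9α-isopropylidenedioxy-12-(tert-butyldimethylsilyloxy)-13,14,15,16-tetranorlabd-8(17)-ene
Conditions: 2-methoxypropene, PPTS (cat.), CH2Cl2, 0 °C
Reagents that add atoms: 2-methoxypropene, COC(C)=C
Why: Acetal exchange, in which the mixed ketal formed at the secondary 7-OH closes onto the syn-diaxial 9α-OH to a bridging 1,3-dioxane that masks both hydroxyls, the tertiary one included, for the oxidation and olefination steps.

Step 8
Reactants: 8 7α,9α-isopropylidenedioxy-12-(tert-butyldimethylsilyloxy)-13,14,15,16-tetranorlabd-8(17)-ene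
Product: 9 7α,9α-isopropylidenedioxy-13,14,15,16-tetranorlabd-8(17)-en-12-ol
Conditions: Bu4NF, THF, rt
Reagents that add atoms: none
Why: Fluoride cleavage of the primary TBS ether; the ketal is stable to Bu4NF.

Step 9
Reactants: 9 7α,9α-isopropylidenedioxy-13,14,15,16-tetranorlabd-8(17)-en-12-ol
Product: 10 7α,9α-isopropylidenedioxy-13,14,15,16-tetranorlabd-8(17)-en-12-al
Conditions: Dess–Martin periodinane, pyridine, CH2Cl2, 0 °C to rt
Reagents that add atoms: none
Why: Dess–Martin oxidation of the primary alcohol to the aldehyde under pyridine buffering, which should spare the acid-labile bridging ketal and the exocyclic alkene.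

Step 10
Reactants: 10 7α,9α-isopropylidenedioxy-13,14,15,16-tetranorlabd-8(17)-en-12-al; 11 ethyltriphenylphosphonium bromide
Product: 15 (12Z)-13-iodo-7α,9α-isopropylidenedioxy-14,15-dinorlabda-8(17),12-diene, via ethylidene ylide 12 (not isolated), via iodoethylphosphonium iodide 13 (not isolated), via iodo ylide 14 (not isolated)
Conditions: 11, n-BuLi, THF, rt; I2, −78 °C; NaN(SiMe3)2, −78 to −20 °C; then 10, −78 °C
Reagents that add atoms: iodine, II
Why: Stork–Zhao-type α-iodo Wittig olefination, in which the ethylidene ylide is iodinated and deprotonated to the iodo ylide, whose kinetically controlled addition to the aldehyde at low temperature should give mainly the Z iodide (C11 cis to I), the geometry that later places C11 on the inside of the diene.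

Step 11
Reactants: 15 (12Z)-13-iodo-7α,9α-isopropylidenedioxy-14,15-dinorlabda-8(17),12-diene; 16 tributyl(vinyl)stannane
Product: 17 7α,9α-isopropylidenedioxylabda-8(17),12Z,14-triene
Conditions: 16, Pd(PPh3)4 (cat.), CuI (cat.), CsF, DMF, rt
Reagents that add atoms: none
Why: Stille coupling with retention of alkene geometry, run with the zerovalent palladium catalyst under CuI/CsF acceleration at rt so that transmetalation should outrun insertion of the vinylpalladium intermediate into the nearby C8=C17 alkene and the (Z)-diene stays far below the temperature of its 1,5-hydrogen shift.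

Step 12
Reactants: 17 7α,9α-isopropylidenedioxylabda-8(17),12Z,14-triene
Product: 18 labda-8(17),12Z,14-triene-7α,9α-diol
Conditions: PPTS (cat.), MeOH, rt
Reagents that add atoms: none
Why: Acid-catalysed transketalisation to methanol should release the strained bridging ketal under conditions too mild to ionise the tertiary allylic C9–O bond or to touch the diene.

Step 13
Reactants: 19 2,4,6-trihydroxyacetophenone
Product: 20 2-hydroxy-4,6-bis(triisopropylsilyloxy)acetophenone
Conditions: TIPSCl (2.1 equiv), imidazole, DMF, rt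
Reagents that add atoms: triisopropylsilyl chloride, CC(C)[Si](Cl)(C(C)C)C(C)C
Why: Silyl ether formation at the 4-OH and at one ortho OH; the remaining ortho hydroxyl is locked in a hydrogen bond to the acetyl carbonyl and should stay free.

Step 14
Reactants: 21 2,4,5-trimethoxybenzoic acid
Product: 22 2,4,5-trimethoxybenzoyl chloride
Conditions: (COCl)2, DMF (cat.), CH2Cl2, 0 °C to rt
Reagents that add atoms: oxalyl chloride, ClC(=O)C(=O)Cl
Why: Acid chloride formation through the Vilsmeier-type chloroiminium catalyst.

Step 15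
Reactants: 20 2-hydroxy-4,6-bis(triisopropylsilyloxy)acetophenone; 22 2,4,5-trimethoxybenzoyl chloride
Product: 23 2-acetyl-3,5-bis(triisopropylsilyloxy)phenyl 2,4,5-trimethoxybenzoate
Conditions: Et3N, DMAP (cat.), CH2Cl2, 0 °C to rt
Reagents that add atoms: none
Why: DMAP-catalysed O-acylation (esterification) of the chelated phenol by the acid chloride.

Step 16
Reactants: 23 2-acetyl-3,5-bis(triisopropylsilyloxy)phenyl 2,4,5-trimethoxybenzoate
Product: 24 1-[2-hydroxy-4,6-bis(triisopropylsilyloxy)phenyl]-3-(2,4,5-trimethoxyphenyl)propane-1,3-dione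
Conditions: LiN(SiMe3)2 (3 equiv), THF, −78 to 0 °C; AcOH
Reagents that add atoms: none
Why: Baker–Venkataraman rearrangement, in which the acetyl enolate attacks the neighbouring aryl ester and the aroyl group moves from O to C, giving the 1,3-diketone and the free phenol.

Step 17
Reactants: 24 1-[2-hydroxy-4,6-bis(triisopropylsilyloxy)phenyl]-3-(2,4,5-trimethoxyphenyl)propane-1,3-dione
Product: 25 5,7-bis(triisopropylsilyloxy)-2',4',5'-trimethoxyflavone
Conditions: TsOH·H2O (cat.), toluene, 80 °C
Reagents that add atoms: none
Why: Acid-catalysed cyclodehydration of the o-hydroxyaryl 1,3-diketone (hemiketal formation, then loss of water) closes the pyranone ring of the chromone, and catalytic acid in a non-polar solvent should leave the aryl TIPS ethers in place.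

Step 18
Reactants: 25 5,7-bis(triisopropylsilyloxy)-2',4',5'-trimethoxyflavone; 18 labda-8(17),12Z,14-triene-7α,9α-diol
Product: 28 O7–SiMe2–C3(chromone) tethered triene, via 3-lithioflavone 26 (not isolated), via 3-chlorodimethylsilylflavone 27 (not isolated)
Conditions: 25, LiN(iPr)2, THF, −78 °C; cannulate into Me2SiCl2 (excess), −78 °C to rt; evaporate; then 18, imidazole, CH2Cl2, 0 °C to rt
Reagents that add atoms: dichlorodimethylsilane, C[Si](C)(Cl)Cl
Why: Directed deprotonation followed by silyl ether formation: the amide base removes the chromone C3–H, the vinyl anion is trapped once by the large excess of Me2SiCl2, and after that excess is pumped off the chlorosilane should silylate only the secondary allylic 7α-OH, the tertiary 9α-OH being too hindered.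

Step 19
Reactants: 28 O7–SiMe2–C3(chromone) tethered triene
Product: 30 tethered cycloadduct, via tethered quinone 29 (not isolated)
Conditions: PhI(OCOCF3)2 (1.05 equiv), NaHCO3, MeCN/H2O (9:1), 0 °C; then 40 °C in the same flask
Reagents that add atoms: water, O
Why: Proposed new method: the trivalent iodine reagent oxidises the electron-rich 2',4',5'-trimethoxyaryl ring (water delivers the two carbonyl oxygens and two molecules of MeOH leave) to the 2-methoxy-5-(chromon-2-yl)-1,4-benzoquinone 29, and on warming its chromonyl-substituted C=C adds to the tethered 12Z-diene in a concerted but asynchronous intramolecular Diels–Alder reaction, C15–Cf forming ahead of C12–Cq; the nearest known reaction types are silicon-tethered intramolecular Diels–Alder reactions, cycloadditions of quinones freed in situ from p-dimethoxyarenes and intramolecular cycloadditions of (Z)-dienes, but a silicon tether that has to span a ten-membered ring to a (Z)-diene has no precedent. The cyclohexene ring (C12, C13, C14, C15, Cf, Cq) is closed by the [4+2] cycloaddition itself, the temporary ten-membered siloxane ring (C12, C11, C9, C8, C7, O7, Si, chromone C3, chromone C2, Cq) closes as a passive consequence of the C12–Cq bond, and the six-membered ene-dione ring is the former arene, dearomatised but not newly closed. C12, Cq and Cf arise together: because the diene is 12Z, C11 sits in the inside position, and in the quinone-endo, chromonyl-exo transition state it ends up cis to the chromonyl group on Cq and to H on Cf, with the two ring carbonyl carbons cis on the other face (a 12E diene would give the C12 epimer). The absolute configuration follows from which diene face is used, and this should be decided by C9 inside the forming tether ring: in a hand-built model (no calculation supports it yet) the small 9-OH points into the fold of that ring and the quaternary C10 points away from it. The selectivities required are therefore the endo topology and one diene face; the first is enforced because the tether running from the inside C11 branch can reach chromone C3 only if the chromonyl group is exo, and the reluctance of a (Z)-diene should be overcome by the strongly electron-poor dienophile, by intramolecularity and by working far below the temperature of the 1,5-hydrogen shift of the diene.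

Step 20
Reactants: 30 tethered cycloadduct
Product: 31 7α-hydroxy adduct
Conditions: Bu4NF, AcOH (1:1), THF, 0 °C to rt
Reagents that add atoms: none
Why: Fluoride-induced desilylation: the two aryl TIPS ethers and the Si–O7 bond are cleaved, and the fluorosilyl group left on chromone C3 forms a silicate that releases the sp2 carbanion next to the C4 carbonyl, which AcOH protonates (protodesilylation) while keeping the medium from epimerising Cf.

Step 21
Reactants: 31 7α-hydroxy adduct
Product: 32 target CNP0241859.1
Conditions: activated MnO2 (excess), CH2Cl2, rt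
Reagents that add atoms: none
Why: MnO2 oxidation, selective for the secondary allylic 7-OH next to C8=C17, should give the 8(17)-en-7-one and leave the tertiary 9-OH, the hydrogen-bonded phenols and the alkenes untouched; the temporary C7 stereocentre disappears.

**Compound list**

1 | (+)-sclareolide | CC1(C)CCC[C@@]2(C)[C@H]1CC[C@@]1(C)OC(=O)C[C@H]21 | starting material
2 | methyl 13,14,15,16-tetranorlabd-8-en-12-oate (5S,10S) | COC(=O)CC1=C(C)CC[C@H]2C(C)(C)CCC[C@]12C | intermediate
3 | 13,14,15,16-tetranorlabd-8-en-12-ol | OCCC1=C(C)CC[C@H]2C(C)(C)CCC[C@]12C | intermediate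
4 | 12-(tert-butyldimethylsilyloxy)-13,14,15,16-tetranorlabd-8-ene | CC(C)(C)[Si](C)(C)OCCC1=C(C)CC[C@H]2C(C)(C)CCC[C@]12C | intermediate
5 | 8α,9α-epoxy-12-(tert-butyldimethylsilyloxy)-13,14,15,16-tetranorlabdane | C[C@@]12CC[C@H]3C(C)(C)CCC[C@]3(C)[C@]1(CCO[Si](C)(C)C(C)(C)C)O2 | intermediate
6 | 12-(tert-butyldimethylsilyloxy)-13,14,15,16-tetranorlabd-8(17)-en-9α-ol | C=C1CC[C@H]2C(C)(C)CCC[C@]2(C)[C@@]1(O)CCO[Si](C)(C)C(C)(C)C | intermediate
7 | 12-(tert-butyldimethylsilyloxy)-13,14,15,16-tetranorlabd-8(17)-ene-7α,9α-diol | C=C1[C@H](O)C[C@H]2C(C)(C)CCC[C@]2(C)[C@@]1(O)CCO[Si](C)(C)C(C)(C)C | intermediate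
8 | 7α,9α-isopropylidenedioxy-12-(tert-butyldimethylsilyloxy)-13,14,15,16-tetranorlabd-8(17)-ene (bridging acetonide on the α face) | C=C1[C@H]3C[C@H]2C(C)(C)CCC[C@]2(C)[C@]1(CCO[Si](C)(C)C(C)(C)C)OC(C)(C)O3 | intermediate
9 | 7α,9α-isopropylidenedioxy-13,14,15,16-tetranorlabd-8(17)-en-12-ol | C=C1[C@H]3C[C@H]2C(C)(C)CCC[C@]2(C)[C@]1(CCO)OC(C)(C)O3 | intermediate
10 | 7α,9α-isopropylidenedioxy-13,14,15,16-tetranorlabd-8(17)-en-12-al | C=C1[C@H]3C[C@H]2C(C)(C)CCC[C@]2(C)[C@]1(CC=O)OC(C)(C)O3 | intermediate
11 | ethyltriphenylphosphonium bromide | CC[P+](c1ccccc1)(c1ccccc1)c1ccccc1.[Br-] | starting material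
12 | ethylidenetriphenylphosphorane | CC=P(c1ccccc1)(c1ccccc1)c1ccccc1 | intermediate
13 | (1-iodoethyl)triphenylphosphonium iodide | CC(I)[P+](c1ccccc1)(c1ccccc1)c1ccccc1.[I-] | intermediate
14 | (1-iodoethylidene)triphenylphosphorane | CC(I)=P(c1ccccc1)(c1ccccc1)c1ccccc1 | intermediate
15 | (12Z)-13-iodo-7α,9α-isopropylidenedioxy-14,15-dinorlabda-8(17),12-diene (C11 cis to I) | C=C1[C@H]3C[C@H]2C(C)(C)CCC[C@]2(C)[C@]1(C/C=C(C)\I)OC(C)(C)O3 | intermediate
16 | tributyl(vinyl)stannane | C=C[Sn](CCCC)(CCCC)CCCC | starting material
17 | 7α,9α-isopropylidenedioxylabda-8(17),12Z,14-triene | C=C1[C@H]3C[C@H]2C(C)(C)CCC[C@]2(C)[C@]1(C/C=C(C)\C=C)OC(C)(C)O3 | intermediate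
18 | labda-8(17),12Z,14-triene-7α,9α-diol | C=C1[C@H](O)C[C@H]2C(C)(C)CCC[C@]2(C)[C@@]1(O)C/C=C(C)\C=C | intermediate
19 | 2,4,6-trihydroxyacetophenone | CC(=O)c1c(O)cc(O)cc1O | starting material
20 | 2-hydroxy-4,6-bis(triisopropylsilyloxy)acetophenone | CC(=O)c1c(O)cc(O[Si](C(C)C)(C(C)C)C(C)C)cc1O[Si](C(C)C)(C(C)C)C(C)C | intermediate
21 | 2,4,5-trimethoxybenzoic acid | COc1cc(OC)c(cc1OC)C(=O)O | starting material
22 | 2,4,5-trimethoxybenzoyl chloride | COc1cc(OC)c(cc1OC)C(=O)Cl | intermediate
23 | 2-acetyl-3,5-bis(triisopropylsilyloxy)phenyl 2,4,5-trimethoxybenzoate | CC(=O)c1c(OC(=O)c2cc(OC)c(OC)cc2OC)cc(O[Si](C(C)C)(C(C)C)C(C)C)cc1O[Si](C(C)C)(C(C)C)C(C)C | intermediate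
24 | 1-[2-hydroxy-4,6-bis(triisopropylsilyloxy)phenyl]-3-(2,4,5-trimethoxyphenyl)propane-1,3-dione | O=C(CC(=O)c1cc(OC)c(OC)cc1OC)c1c(O)cc(O[Si](C(C)C)(C(C)C)C(C)C)cc1O[Si](C(C)C)(C(C)C)C(C)C | intermediate
25 | 5,7-bis(triisopropylsilyloxy)-2',4',5'-trimethoxyflavone | COc1cc(OC)c(cc1OC)-c1cc(=O)c2c(O[Si](C(C)C)(C(C)C)C(C)C)cc(O[Si](C(C)C)(C(C)C)C(C)C)cc2o1 | intermediate
26 | 3-lithio-5,7-bis(triisopropylsilyloxy)-2',4',5'-trimethoxyflavone | COc1cc(OC)c(cc1OC)-c1c([Li])c(=O)c2c(O[Si](C(C)C)(C(C)C)C(C)C)cc(O[Si](C(C)C)(C(C)C)C(C)C)cc2o1 | intermediate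
27 | 3-(chlorodimethylsilyl)-5,7-bis(triisopropylsilyloxy)-2',4',5'-trimethoxyflavone | COc1cc(OC)c(cc1OC)-c1c([Si](C)(C)Cl)c(=O)c2c(O[Si](C(C)C)(C(C)C)C(C)C)cc(O[Si](C(C)C)(C(C)C)C(C)C)cc2o1 | intermediate
28 | tethered triene: labda-8(17),12Z,14-trien-9α-ol whose 7α-oxygen carries a SiMe2 group bonded to C3 of flavone 25 | C=C1[C@H](O[Si](C)(C)c3c(-c4cc(OC)c(OC)cc4OC)oc5cc(O[Si](C(C)C)(C(C)C)C(C)C)cc(O[Si](C(C)C)(C(C)C)C(C)C)c5c3=O)C[C@H]2C(C)(C)CCC[C@]2(C)[C@@]1(O)C/C=C(C)\C=C | intermediate
29 | tethered quinone: as 28, with the aryl ring oxidised to the 2-methoxy-5-(chromon-2-yl)-1,4-benzoquinone | C=C1[C@H](O[Si](C)(C)c3c(C4=CC(=O)C(OC)=CC4=O)oc5cc(O[Si](C(C)C)(C(C)C)C(C)C)cc(O[Si](C(C)C)(C(C)C)C(C)C)c5c3=O)C[C@H]2C(C)(C)CCC[C@]2(C)[C@@]1(O)C/C=C(C)\C=C | intermediate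
30 | tethered cycloadduct: cis-fused cyclohexene/2-methoxy-ene-dione with C11, chromonyl and H on Cf cis (C12 R, Cf R, Cq S); O7–SiMe2–C3 siloxane bridge; 5,7-bis(TIPS) ether | C=C1[C@H]3C[C@H]2C(C)(C)CCC[C@]2(C)[C@@]1(O)C[C@@H]1C(C)=CC[C@H]2C(=O)C(OC)=CC(=O)[C@@]12c1c([Si](C)(C)O3)c(=O)c2c(O[Si](C(C)C)(C(C)C)C(C)C)cc(O[Si](C(C)C)(C(C)C)C(C)C)cc2o1 | intermediate
31 | 7α-hydroxy adduct: the target with a 7α-OH in place of the C7 ketone | C=C1[C@H](O)C[C@H]2C(C)(C)CCC[C@]2(C)[C@@]1(O)C[C@@H]1C(C)=CC[C@H]2C(=O)C(OC)=CC(=O)[C@@]12c1cc(=O)c2c(O)cc(O)cc2o1 | intermediate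
32 | target CNP0241859.1 | C=C1C(=O)C[C@H]2C(C)(C)CCC[C@]2(C)[C@@]1(O)C[C@@H]1C(C)=CC[C@H]2C(=O)C(OC)=CC(=O)[C@@]12c1cc(=O)c2c(O)cc(O)cc2o1 | target

**Summary**

Total step count: 21.
Longest linear sequence: 16 steps (steps 1 to 12, then 18 to 21, from (+)-sclareolide).

Steps most likely to fail

1. Step 19 (proposed new method). What may go wrong: hydrolytic loss of the Si–O7 link during the oxidation; a cycloaddition too slow to outrun decay of the quinone or the 1,5-hydrogen shift of the (Z)-diene; closure on the wrong diene face. Fallback with known chemistry, untethered: it sets out from flavone 25 and triene acetonide 17 and returns at 31. Flavone 25 is oxidised with PhI(OCOCF3)2 in wet MeCN to 2-[5,7-bis(triisopropylsilyloxy)-4-oxochromen-2-yl]-5-methoxy-1,4-benzoquinone F1. F1 and 17 are then combined in CH2Cl2 under high pressure (about 12 to 15 kbar, rt), the established way of forcing unreactive (Z)-dienes into intermolecular Diels–Alder reactions, to give the acetonide-protected 5,7-bis(TIPS) cycloadduct F2. The acetonide keeps the two hydroxyls from adding to the quinone under pressure. Quinone-endo addition should give the same relative configuration at C12, Cq and Cf, and the regiochemistry is expected from bonding first between the two unhindered termini (C15 and the quinone CH). The diene face is then controlled only weakly by C9, so the wanted diastereomer would have to be separated by chromatography. Bu4NF/AcOH removes the two TIPS ethers to give the acetonide diphenol F3, and PPTS in MeOH releases the 7α,9α-diol, which is 31.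

2. Step 18. What may go wrong: attack of a second lithioflavone on the chlorosilane to give a diarylsilane; migration of the TIPS group from O5 to the lithiated C3; hydrolysis of chlorosilane 27 before it meets the hindered axial alcohol. Fallback through an isolable hydrosilane and a catalytic Si–O coupling: it sets out from 25 and 18 and returns at 28. Lithioflavone 26 (generated as before, held at −78 °C for a few minutes only) is quenched with chlorodimethylsilane, which has a single leaving group, to give the chromatographable 3-(dimethylsilyl)-5,7-bis(triisopropylsilyloxy)-2',4',5'-trimethoxyflavone F4. F4 is then joined to the 7α-OH of 18 by dehydrogenative silylation (Rh2(O2CC3F7)4, a divalent rhodium carboxylate, cat., CH2Cl2, rt, with loss of hydrogen). This coupling silylates secondary alcohols in preference to tertiary ones and should leave the alkenes alone, giving 28.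

3. Step 20. What may go wrong: incomplete cleavage of the C3–Si bond once the Si–O bonds are gone; epimerisation at Cf or degradation of the ene-dione by basic fluoride. Fallback that breaks the C3–Si bond electrophilically instead of nucleophilically: it sets out from 30 and returns at 31. Cycloadduct 30 is treated with CF3CO2H in wet CH2Cl2 at −20 to 0 °C. Chromone C3 is the α-carbon of a vinylogous ester and should be protonated ipso to silicon (β-silyl-stabilised oxocarbenium ion at C2); the silyl group stays on O7 and is hydrolysed on work-up, giving the 5,7-bis(TIPS) 7α,9α-diol adduct F5. The two aryl TIPS ethers are then removed with non-basic Et3N·3HF in MeCN to give 31.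

Further compounds
F1 | step 19 | 2-[5,7-bis(triisopropylsilyloxy)-4-oxochromen-2-yl]-5-methoxy-1,4-benzoquinone | COC1=CC(=O)C(=CC1=O)c1cc(=O)c2c(O[Si](C(C)C)(C(C)C)C(C)C)cc(O[Si](C(C)C)(C(C)C)C(C)C)cc2o1
F2 | step 19 | acetonide-protected 5,7-bis(TIPS) cycloadduct (7α,9α-isopropylidenedioxy analogue of 31 with both phenols as TIPS ethers) | C=C1[C@H]3C[C@H]2C(C)(C)CCC[C@]2(C)[C@]1(C[C@@H]4C(C)=CC[C@H]5C(=O)C(OC)=CC(=O)[C@@]45c4cc(=O)c5c(O[Si](C(C)C)(C(C)C)C(C)C)cc(O[Si](C(C)C)(C(C)C)C(C)C)cc5o4)OC(C)(C)O3
F3 | step 19 | acetonide diphenol (7α,9α-isopropylidenedioxy analogue of 31) | C=C1[C@H]3C[C@H]2C(C)(C)CCC[C@]2(C)[C@]1(C[C@@H]4C(C)=CC[C@H]5C(=O)C(OC)=CC(=O)[C@@]45c4cc(=O)c5c(O)cc(O)cc5o4)OC(C)(C)O3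
F4 | step 18 | 3-(dimethylsilyl)-5,7-bis(triisopropylsilyloxy)-2',4',5'-trimethoxyflavone | COc1cc(OC)c(cc1OC)-c1c([SiH](C)C)c(=O)c2c(O[Si](C(C)C)(C(C)C)C(C)C)cc(O[Si](C(C)C)(C(C)C)C(C)C)cc2o1
F5 | step 20 | 5,7-bis(TIPS) 7α,9α-diol adduct (31 with both phenols as TIPS ethers) | C=C1[C@H](O)C[C@H]2C(C)(C)CCC[C@]2(C)[C@@]1(O)C[C@@H]1C(C)=CC[C@H]2C(=O)C(OC)=CC(=O)[C@@]12c1cc(=O)c2c(O[Si](C(C)C)(C(C)C)C(C)C)cc(O[Si](C(C)C)(C(C)C)C(C)C)cc2o1
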